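The fourteen-membered ring (C1 = the CH stereocentre, then C2, C3=C4 bearing CO2H, C7=C8, C11=C12, to C14) is opened at C9–C10, the central bond of the C7=C8/C11=C12 1,5-diene, which is allylic on both flanks and lies farthest from C1 and the enoate. In one operation the C10 carbanion of a Z-allylic phenyl sulfone displaces an E-allylic bromide at C9, forming that bond and the macrocycle while leaving all three ring alkenes untouched. The precursor is an acyclic (R)-configured methyl Z-enoate carrying the nerol-derived sulfone at one end and the bromide at the other; saponification and palladium-catalysed hydride desulfonylation then finish the acid.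

Key step: step 16

Remark (numbering): ring atoms C1–C14 as defined above, with C15(=C16H2) on C1; the same locants are used for the open-chain intermediates.
Remark (structure check): C1 is R; C3=C4 is Z by CIP (ring carbons C2 and C5 trans), C7=C8 is E and C11=C12 is Z; compounds 21 and 22 as drawn carry exactly these elements, so no structure needed correction.
Remark (assumption): 4 (oxirane carbon) and 18 (phosphonate α-carbon) are used as racemates at centres that are destroyed later, 8 is drawn as its E isomer, and 22 and 23 are carried as both C10 epimers.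
Remark (design): the sulfone is installed first so that the Z geometry comes from nerol, the conjugate addition is run without base because the C10 protons sit six atoms from the enoate β-carbon, and the allylic bromide is made only one step before ring closure.

Step 1
Reactants: 1 nerol
Product: 2 neryl bromide
Conditions: PBr3 (0.4 equiv), Et2O, −10 °C
Reagents that add atoms: phosphorus tribromide, BrP(Br)Br
Why: Low-temperature bromination of a primary allylic alcohol with PBr3 (substitution through the bromophosphite) should give the primary bromide without allylic transposition and with the Z alkene retained.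

Step 2
Reactants: 2 neryl bromide
Product: 3 neryl phenyl sulfone
Conditions: PhSO2Na (1.3 equiv), DMF, rt
Reagents that add atoms: sodium benzenesulfinate, [Na+].[O-]S(=O)c1ccccc1
Why: SN2 S-alkylation of the ambident sulfinate by the primary allylic bromide in a dipolar aprotic solvent should give the sulfone with the Z geometry intact.

Step 3
Reactants: 3 neryl phenyl sulfone
Product: 4 terminal epoxide of neryl phenyl sulfone
Conditions: mCPBA (1.0 equiv), NaHCO3, CH2Cl2, 0 °C
Reagents that add atoms: 3-chloroperoxybenzoic acid, OOC(=O)c1cccc(Cl)c1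
Why: Prilezhaev epoxidation is expected at the electron-rich terminal trisubstituted alkene only, because the other alkene is deactivated by the allylic sulfonyl group, and the new oxirane centre forms as a racemate that is destroyed in step 4.

Step 4
Reactants: 4 terminal epoxide of neryl phenyl sulfone
Product: 5 (4Z)-4-methyl-6-(phenylsulfonyl)hex-4-enal
Conditions: HIO4·2H2O (1.2 equiv), THF/Et2O, 0 °C to rt
Reagents that add atoms: none
Why: Periodic acid opens the epoxide to the glycol and cleaves it in the same flask (Malaprade-type glycol cleavage), the oxygen taken up from the reagent leaving in the acetone, so that the aldehyde carbon that becomes C1 is unveiled.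

Step 5
Reactants: 5 (4Z)-4-methyl-6-(phenylsulfonyl)hex-4-enal
Product: 6 methyl (2E,6Z)-6-methyl-8-(phenylsulfonyl)octa-2,6-dienoate
Conditions: Ph3P=CHCO2Me (1.2 equiv), CH2Cl2, rt
Reagents that add atoms: methyl (triphenylphosphoranylidene)acetate, COC(=O)C=P(c1ccccc1)(c1ccccc1)c1ccccc1
Why: Wittig olefination with a stabilised ylide should give the E-enoate and needs no added base, so the acidic allylic sulfone is left alone.

Step 6
Reactants: 7 6-methylhept-5-en-2-one (sulcatone)
Product: 8 2,4,6-triisopropylbenzenesulfonyl hydrazone of sulcatone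
Conditions: 2,4,6-triisopropylbenzenesulfonohydrazide (1.0 equiv), MeOH, cat. HCl, rt
Reagents that add atoms: 2,4,6-triisopropylbenzenesulfonohydrazide, NNS(=O)(=O)c1c(C(C)C)cc(C(C)C)cc1C(C)C
Why: Acid-catalysed condensation of the methyl ketone with the arenesulfonyl hydrazide gives the hydrazone required for a Shapiro reaction.

Step 7
Reactants: 8 2,4,6-triisopropylbenzenesulfonyl hydrazone of sulcatone
Product: 11 potassium trifluoro(6-methylhepta-1,5-dien-2-yl)borate, via (6-methylhepta-1,5-dien-2-yl)lithium 9 (not isolated), via lithium triisopropoxy(6-methylhepta-1,5-dien-2-yl)borate 10 (not isolated)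
Conditions: n-BuLi (2.2 equiv), THF, −78 to 0 °C; B(Oi-Pr)3, −78 °C to rt; aq. KHF2, rt
Reagents that add atoms: n-butyllithium, [Li]CCCC; triisopropyl borate, CC(C)OB(OC(C)C)OC(C)C; potassium hydrogen difluoride, [K+].[F-].F
Why: Shapiro reaction, in which the second deprotonation occurs at the methyl group and loss of sulfinate and N2 gives the 1-alken-2-yllithium, followed by trapping with the borate ester and conversion into the bench-stable trifluoroborate with KHF2.

Step 8
Reactants: 6 methyl (2E,6Z)-6-methyl-8-(phenylsulfonyl)octa-2,6-dienoate; 11 potassium trifluoro(6-methylhepta-1,5-dien-2-yl)borate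
Product: 12 methyl (3R,6Z)-6-methyl-3-(6-methylhepta-1,5-dien-2-yl)-8-(phenylsulfonyl)oct-6-enoate
Conditions: 11 (2.5 equiv), [Rh(cod)2]BF4 (5 mol %), (S)-BINAP (6 mol %), toluene/H2O (10:1), 100 °C
Reagents that add atoms: none
Why: Hayashi–Miyaura rhodium-catalysed asymmetric 1,4-addition, in which the alkenylrhodium species formed by transmetalation inserts the E-enoate and the (S)-BINAP ligand is expected, by the facial model established for E-crotonates (attack on the α-si face), to give (R)-C1, while the base-free medium keeps the C10 position from adding to the enoate.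

Step 9
Reactants: 12 methyl (3R,6Z)-6-methyl-3-(6-methylhepta-1,5-dien-2-yl)-8-(phenylsulfonyl)oct-6-enoate
Product: 13 (3R,6Z)-6-methyl-3-(6-methylhepta-1,5-dien-2-yl)-8-(phenylsulfonyl)oct-6-enal
Conditions: i-Bu2AlH (1.2 equiv), CH2Cl2, −78 °C; MeOH, then aq. potassium sodium tartrate
Reagents that add atoms: none
Why: Partial ester reduction with i-Bu2AlH at −78 °C stops at the aluminium hemiacetal, which gives the aldehyde on work-up, and C1 is β to the carbonyl and cannot epimerise.

Step 10
Reactants: 14 5-bromo-2-methylpent-2-ene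
Product: 15 (2E)-5-bromo-2-methylpent-2-en-1-ol
Conditions: SeO2 (0.3 equiv), t-BuOOH (2 equiv), CH2Cl2, 0 °C to rt
Reagents that add atoms: selenium dioxide, O=[Se]=O; tert-butyl hydroperoxide, CC(C)(C)OO
Why: Riley allylic oxidation in its catalytic SeO2/t-BuOOH form proceeds by ene reaction and [2,3]-sigmatropic shift and is known to hydroxylate the E-methyl group of a gem-dimethyl trisubstituted alkene, which sets the C7=C8 geometry.

Step 11
Reactants: 15 (2E)-5-bromo-2-methylpent-2-en-1-ol
Product: 16 tert-butyldimethylsilyl ether of 15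
Conditions: t-BuMe2SiCl (1.1 equiv), imidazole, CH2Cl2, 0 °C to rt
Reagents that add atoms: tert-butyldimethylsilyl chloride, CC(C)(C)[Si](C)(C)Cl
Why: Standard silylation of the primary allylic alcohol protects the future C9 oxygen through the two carbanion steps that follow.

Step 12
Reactants: 16 tert-butyldimethylsilyl ether of 15; 17 methyl bis(2,2,2-trifluoroethyl)phosphonoacetate
Product: 18 methyl (5E)-2-[bis(2,2,2-trifluoroethoxy)phosphoryl]-7-(tert-butyldimethylsilyloxy)-6-methylhept-5-enoate
Conditions: 17 (2 equiv), NaH (1.9 equiv), DMF, 0 °C; then 16, NaI (cat.), 50 °C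
Reagents that add atoms: none
Why: C-alkylation of the sodium phosphonoacetate by the primary bromide under iodide catalysis, with excess phosphonate to hold back dialkylation, should give the α-substituted reagent, whose new α-centre is racemic and disappears in step 13.

Step 13
Reactants: 13 (3R,6Z)-6-methyl-3-(6-methylhepta-1,5-dien-2-yl)-8-(phenylsulfonyl)oct-6-enal; 18 methyl (5E)-2-[bis(2,2,2-trifluoroethoxy)phosphoryl]-7-(tert-butyldimethylsilyloxy)-6-methylhept-5-enoate
Product: 19 silyl-protected seco Z-enoate
Conditions: 18 (1.4 equiv), KN(SiMe3)2 (1.3 equiv), 18-crown-6 (4 equiv), THF, −78 °C; then 13, −78 to −40 °C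
Reagents that add atoms: none
Why: Still–Gennari olefination, in which the electron-poor bis(trifluoroethyl) phosphonate with a dissociated potassium counter-ion eliminates rapidly from the kinetic adduct and should give the Z-enoate (C2 cis to CO2Me), the preformed phosphonate anion being too weak a base to deprotonate the sulfone.

Step 14
Reactants: 19 silyl-protected seco Z-enoate
Product: 20 seco allylic alcohol
Conditions: HF·pyridine, pyridine, THF, 0 °C to rt
Reagents that add atoms: none
Why: Fluoride-mediated cleavage of the primary silyl ether under buffered, non-basic conditions should leave the allylic sulfone, the enoate and the alkenes untouched.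

Step 15
Reactants: 20 seco allylic alcohol
Product: 21 seco sulfone bromide
Conditions: CBr4 (1.3 equiv), PPh3 (1.4 equiv), CH2Cl2, 0 °C
Reagents that add atoms: carbon tetrabromide, BrC(Br)(Br)Br
Why: Appel bromination of the primary allylic alcohol at 0 °C proceeds by SN2 displacement of the oxyphosphonium ion and should keep the E geometry at C7=C8.

Step 16
Reactants: 21 seco sulfone bromide
Product: 22 macrocyclic sulfone methyl ester
Conditions: KN(SiMe3)2 (1.15 equiv), THF, −40 to −10 °C, 21 added by syringe pump over 8 h to a final concentration of about 2 mM; aq. NH4Cl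
Reagents that add atoms: none
Why: KN(SiMe3)2 removes the C10 proton, which is allylic and α to the sulfonyl group and therefore the most acidic in 21, and the carbanion displaces bromide from the primary E-allylic C9 in an intramolecular SN2 reaction. The closest known reaction type is the alkylation of α-sulfonyl allyl carbanions by allylic halides, used to join isoprenoid chains and to close fourteen-membered carbocycles. The ring is closed in a 14-exo-tet mode, which slow addition and high dilution make competitive with oligomerisation. C10 becomes a stereocentre with no controlling element, so both epimers are expected, which is harmless because the centre is removed in step 18. The step needs C10 deprotonation over enoate γ-deprotonation (secured by the sulfone acidity and only a slight excess of base), α- over γ-alkylation with the Z-C11=C12 geometry retained (secured by charge localisation next to sulfur at low temperature) and SN2 over SN2′ at the unhindered CH2Br. The α-branched Z-enoate is a poor Michael and acyl acceptor and C1 carries no acidic proton, so both should be spectators.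

Step 17
Reactants: 22 macrocyclic sulfone methyl ester
Product: 23 macrocyclic sulfone acid
Conditions: LiOH·H2O (10 equiv), THF/MeOH/H2O, 50 °C; then 1 M HCl
Reagents that add atoms: lithium hydroxide, [Li+].[OH-]
Why: Saponification (BAc2) of the hindered methyl ester should proceed on warming, hydroxide being too weak a base to deprotonate C10 to a meaningful extent.

Step 18
Reactants: 23 macrocyclic sulfone acid
Product: 24 CNP0269207.1
Conditions: PdCl2(dppp) (10 mol %), LiBHEt3 (4 equiv), THF, 0 °C to rt; then 1 M HCl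
Reagents that add atoms: none
Why: Palladium-catalysed reductive desulfonylation, in which zerovalent palladium formed in the flask ionises the allylic sulfone to a π-allyl complex and hydride from LiBHEt3 enters at the less substituted terminus C10, keeping C11=C12 in place with its Z geometry and erasing the C10 stereocentre, while the lithium carboxylate formed by the first equivalent of hydride is inert.

Compound list
1 | nerol, (2Z)-3,7-dimethylocta-2,6-dien-1-ol | CC(C)=CCC/C(C)=C\CO | starting material
2 | neryl bromide, (2Z)-1-bromo-3,7-dimethylocta-2,6-diene | CC(C)=CCC/C(C)=C\CBr | intermediate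
3 | neryl phenyl sulfone, {[(2Z)-3,7-dimethylocta-2,6-dien-1-yl]sulfonyl}benzene | CC(C)=CCC/C(C)=C\CS(=O)(=O)c1ccccc1 | intermediate
4 | 2,2-dimethyl-3-[(3Z)-3-methyl-5-(phenylsulfonyl)pent-3-en-1-yl]oxirane, racemic | CC1(C)OC1CC/C(C)=C\CS(=O)(=O)c1ccccc1 | intermediate
5 | (4Z)-4-methyl-6-(phenylsulfonyl)hex-4-enal | O=CCC/C(C)=C\CS(=O)(=O)c1ccccc1 | intermediate
6 | methyl (2E,6Z)-6-methyl-8-(phenylsulfonyl)octa-2,6-dienoate | COC(=O)/C=C/CC/C(C)=C\CS(=O)(=O)c1ccccc1 | intermediate
7 | 6-methylhept-5-en-2-one (sulcatone) | CC(=O)CCC=C(C)C | starting material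
8 | N'-[(2E)-6-methylhept-5-en-2-ylidene]-2,4,6-triisopropylbenzenesulfonohydrazide | C/C(CCC=C(C)C)=N\NS(=O)(=O)c1c(C(C)C)cc(C(C)C)cc1C(C)C | intermediate
9 | (6-methylhepta-1,5-dien-2-yl)lithium, formed in the flask | [Li]C(=C)CCC=C(C)C | intermediate
10 | lithium triisopropoxy(6-methylhepta-1,5-dien-2-yl)borate, formed in the flask | [Li+].C=C(CCC=C(C)C)[B-](OC(C)C)(OC(C)C)OC(C)C | intermediate
11 | potassium trifluoro(6-methylhepta-1,5-dien-2-yl)borate | [K+].C=C(CCC=C(C)C)[B-](F)(F)F | intermediate
12 | methyl (3R,6Z)-6-methyl-3-(6-methylhepta-1,5-dien-2-yl)-8-(phenylsulfonyl)oct-6-enoate | C=C(CCC=C(C)C)[C@H](CC/C(C)=C\CS(=O)(=O)c1ccccc1)CC(=O)OC | intermediate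
13 | (3R,6Z)-6-methyl-3-(6-methylhepta-1,5-dien-2-yl)-8-(phenylsulfonyl)oct-6-enal | C=C(CCC=C(C)C)[C@H](CC/C(C)=C\CS(=O)(=O)c1ccccc1)CC=O | intermediate
14 | 5-bromo-2-methylpent-2-ene | CC(C)=CCCBr | starting material
15 | (2E)-5-bromo-2-methylpent-2-en-1-ol | OC/C(C)=C/CCBr | intermediate
16 | {[(2E)-5-bromo-2-methylpent-2-en-1-yl]oxy}(tert-butyl)dimethylsilane | CC(C)(C)[Si](C)(C)OC/C(C)=C/CCBr | intermediate
17 | methyl bis(2,2,2-trifluoroethyl)phosphonoacetate | COC(=O)CP(=O)(OCC(F)(F)F)OCC(F)(F)F | starting material
18 | methyl (5E)-2-[bis(2,2,2-trifluoroethoxy)phosphoryl]-7-(tert-butyldimethylsilyloxy)-6-methylhept-5-enoate, racemic at C2 | COC(=O)C(CC/C=C(\C)CO[Si](C)(C)C(C)(C)C)P(=O)(OCC(F)(F)F)OCC(F)(F)F | intermediate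
19 | methyl (2Z,5R,8Z)-2-[(3E)-5-(tert-butyldimethylsilyloxy)-4-methylpent-3-en-1-yl]-8-methyl-5-(6-methylhepta-1,5-dien-2-yl)-10-(phenylsulfonyl)deca-2,8-dienoate | C=C(CCC=C(C)C)[C@H](CC/C(C)=C\CS(=O)(=O)c1ccccc1)C/C=C(\C(=O)OC)CC/C=C(\C)CO[Si](C)(C)C(C)(C)C | intermediate
20 | methyl (2Z,5R,8Z)-2-[(3E)-5-hydroxy-4-methylpent-3-en-1-yl]-8-methyl-5-(6-methylhepta-1,5-dien-2-yl)-10-(phenylsulfonyl)deca-2,8-dienoate | C=C(CCC=C(C)C)[C@H](CC/C(C)=C\CS(=O)(=O)c1ccccc1)C/C=C(\C(=O)OC)CC/C=C(\C)CO | intermediate
21 | seco sulfone bromide, methyl (2Z,5R,8Z)-2-[(3E)-5-bromo-4-methylpent-3-en-1-yl]-8-methyl-5-(6-methylhepta-1,5-dien-2-yl)-10-(phenylsulfonyl)deca-2,8-dienoate | C=C(CCC=C(C)C)[C@H](CC/C(C)=C\CS(=O)(=O)c1ccccc1)C/C=C(\C(=O)OC)CC/C=C(\C)CBr | intermediate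
22 | methyl (1R,3Z,7E,11Z)-8,12-dimethyl-1-(6-methylhepta-1,5-dien-2-yl)-10-(phenylsulfonyl)cyclotetradeca-3,7,11-triene-4-carboxylate, ring locants as in the opening paragraph, both C10 epimers | C=C(CCC=C(C)C)[C@H]1C/C=C(\C(=O)OC)CC/C=C(\C)CC(S(=O)(=O)c2ccccc2)/C=C(/C)CC1 | intermediate
23 | (1R,3Z,7E,11Z)-8,12-dimethyl-1-(6-methylhepta-1,5-dien-2-yl)-10-(phenylsulfonyl)cyclotetradeca-3,7,11-triene-4-carboxylic acid, both C10 epimers | C=C(CCC=C(C)C)[C@H]1C/C=C(\C(=O)O)CC/C=C(\C)CC(S(=O)(=O)c2ccccc2)/C=C(/C)CC1 | intermediate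
24 | CNP0269207.1, (1R,3Z,7E,11Z)-8,12-dimethyl-1-(6-methylhepta-1,5-dien-2-yl)cyclotetradeca-3,7,11-triene-4-carboxylic acid | C=C(CCC=C(C)C)[C@H]1C/C=C(\C(=O)O)CC/C=C(\C)CC/C=C(/C)CC1 | target

Total step count: 18.
Longest linear sequence: 13 steps (nerol 1 to 24 through steps 1–5, 8, 9 and 13–18).

Steps most likely to fail

Step 16 (ring closure). What may go wrong: intermolecular alkylation to oligomers, or base-induced loss of HBr from the allylic bromide, overtakes the entropically costly closure. The fallback sets out from aldehyde 13 and alcohol 15 and returns at 22. It exchanges the two bond formations, so that C9–C10 is made between two molecules and the ring is closed at C3=C4 by an intramolecular Still–Gennari olefination. Aldehyde 13 is protected (HC(OMe)3, pyridinium p-toluenesulfonate, MeOH) as the dimethyl acetal of 13 F1, and 15 is brominated (CBr4, PPh3, CH2Cl2) to (2E)-1,5-dibromo-2-methylpent-2-ene F2. The C10 anion of F1 (n-BuLi, THF, −78 °C) is alkylated by F2 at its allylic bromide, which reacts far faster than the remote primary bromide, to give the C9–C10 coupled bromo acetal F3. That remaining bromide alkylates the sodium salt of 17 (NaH, NaI, DMF) to give the phosphonate acetal F4. Pyridinium p-toluenesulfonate in wet acetone frees the aldehyde phosphonate F5, and KN(SiMe3)2 with 18-crown-6 in THF at high dilution closes the ring to 22, the kinetic preference of the reagent matching the trans arrangement of C2 and C5 that the ring favours.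

Step 8 (asymmetric conjugate addition). What may go wrong: insertion of the β-alkyl enoate into the hindered α-substituted alkenyl–rhodium bond is slow, so that protodeboronation uses up 11, or the facial selectivity is insufficient. The fallback sets out from nerol 1 (with hydrazone 8 as the alkenyl source) and returns at 12. It sets C1 by auxiliary-controlled, copper-mediated conjugate addition on a substrate that carries no acidic sulfone. Nerol is silylated (t-BuPh2SiCl, imidazole) to neryl tert-butyldiphenylsilyl ether F6, epoxidised at the terminal alkene (mCPBA) to the epoxide F7 and cleaved (HIO4·2H2O) to (4Z)-6-(tert-butyldiphenylsilyloxy)-4-methylhex-4-enal F8. Masamune–Roush olefination (LiCl, i-Pr2NEt, MeCN) with the known reagent diethyl {2-oxo-2-[(4S)-2-oxo-4-phenyl-1,3-oxazolidin-3-yl]ethyl}phosphonate gives the N-enoyl oxazolidinone F9. Alkenyllithium 9, generated from 8 as in step 7, is transmetalated with MgBr2·OEt2 to (6-methylhepta-1,5-dien-2-yl)magnesium bromide F10 and added with CuBr·SMe2 in THF/Me2S at −40 °C to F9. The magnesium-chelated s-cis imide is attacked on the face away from the 4-phenyl group, giving the conjugate adduct F11 with (R)-C1. Methanolysis (NaOMe, MeOH, 0 °C) returns the auxiliary and gives the silyloxy methyl ester F12; n-Bu4NF gives the allylic alcohol F13; PBr3 gives the allylic bromide F14; and PhSO2Na in DMF gives 12.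

Step 18 (desulfonylation). What may go wrong: ionisation of the sulfone is slow on the poorly soluble lithium carboxylate, which gives the π-allyl palladium intermediate time to equilibrate, with loss of the Z geometry or migration of the C11=C12 alkene. The fallback sets out from 22, bypasses 23 and returns at 24. It takes the carboxyl carbon through the reduction at the alcohol oxidation level. i-Bu2AlH (CH2Cl2, −78 °C) reduces the ester of 22 to the macrocyclic sulfone allylic alcohol F15, and PdCl2(dppp)/LiBHEt3 on this neutral, soluble substrate gives the desulfonylated allylic alcohol F16. MnO2 (CH2Cl2) then gives the Z-enal F17, which is oxidised at once (NaClO2, NaH2PO4, 2-methylbut-2-ene, t-BuOH/H2O; Pinnick oxidation) to 24.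

Further compounds
F1 | step 16 | dimethyl acetal of 13, {[(2Z,6R)-8,8-dimethoxy-3-methyl-6-(6-methylhepta-1,5-dien-2-yl)oct-2-en-1-yl]sulfonyl}benzene | C=C(CCC=C(C)C)[C@H](CC/C(C)=C\CS(=O)(=O)c1ccccc1)CC(OC)OC
F2 | step 16 | (2E)-1,5-dibromo-2-methylpent-2-ene | BrCC/C=C(\C)CBr
F3 | step 16 | C9–C10 coupled bromo acetal (C10 epimers) | C=C(CCC=C(C)C)[C@H](CC/C(C)=C\C(C/C(C)=C/CCBr)S(=O)(=O)c1ccccc1)CC(OC)OC
F4 | step 16 | phosphonate acetal (mixture at C4 and C10) | C=C(CCC=C(C)C)[C@H](CC/C(C)=C\C(C/C(C)=C/CCC(C(=O)OC)P(=O)(OCC(F)(F)F)OCC(F)(F)F)S(=O)(=O)c1ccccc1)CC(OC)OC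
F5 | step 16 | aldehyde phosphonate (mixture at C4 and C10) | C=C(CCC=C(C)C)[C@H](CC/C(C)=C\C(C/C(C)=C/CCC(C(=O)OC)P(=O)(OCC(F)(F)F)OCC(F)(F)F)S(=O)(=O)c1ccccc1)CC=O
F6 | step 8 | neryl tert-butyldiphenylsilyl ether | CC(C)=CCC/C(C)=C\CO[Si](c1ccccc1)(c1ccccc1)C(C)(C)C
F7 | step 8 | terminal epoxide of F6, racemic | CC1(C)OC1CC/C(C)=C\CO[Si](c1ccccc1)(c1ccccc1)C(C)(C)C
F8 | step 8 | (4Z)-6-(tert-butyldiphenylsilyloxy)-4-methylhex-4-enal | O=CCC/C(C)=C\CO[Si](c1ccccc1)(c1ccccc1)C(C)(C)C
F9 | step 8 | (4S)-3-[(2E,6Z)-8-(tert-butyldiphenylsilyloxy)-6-methylocta-2,6-dienoyl]-4-phenyl-1,3-oxazolidin-2-one | O=C(/C=C/CC/C(C)=C\CO[Si](c1ccccc1)(c1ccccc1)C(C)(C)C)N1C(=O)OC[C@@H]1c1ccccc1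
F10 | step 8 | (6-methylhepta-1,5-dien-2-yl)magnesium bromide | C=C(CCC=C(C)C)[Mg]Br
F11 | step 8 | (4S)-3-[(3R,6Z)-8-(tert-butyldiphenylsilyloxy)-6-methyl-3-(6-methylhepta-1,5-dien-2-yl)oct-6-enoyl]-4-phenyl-1,3-oxazolidin-2-one | C=C(CCC=C(C)C)[C@H](CC/C(C)=C\CO[Si](c1ccccc1)(c1ccccc1)C(C)(C)C)CC(=O)N1C(=O)OC[C@@H]1c1ccccc1
F12 | step 8 | methyl (3R,6Z)-8-(tert-butyldiphenylsilyloxy)-6-methyl-3-(6-methylhepta-1,5-dien-2-yl)oct-6-enoate | C=C(CCC=C(C)C)[C@H](CC/C(C)=C\CO[Si](c1ccccc1)(c1ccccc1)C(C)(C)C)CC(=O)OC
F13 | step 8 | methyl (3R,6Z)-8-hydroxy-6-methyl-3-(6-methylhepta-1,5-dien-2-yl)oct-6-enoate | C=C(CCC=C(C)C)[C@H](CC/C(C)=C\CO)CC(=O)OC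
F14 | step 8 | methyl (3R,6Z)-8-bromo-6-methyl-3-(6-methylhepta-1,5-dien-2-yl)oct-6-enoate | C=C(CCC=C(C)C)[C@H](CC/C(C)=C\CBr)CC(=O)OC
F15 | step 18 | [(1R,3Z,7E,11Z)-8,12-dimethyl-1-(6-methylhepta-1,5-dien-2-yl)-10-(phenylsulfonyl)cyclotetradeca-3,7,11-trien-4-yl]methanol, both C10 epimers | C=C(CCC=C(C)C)[C@H]1C/C=C(\CO)CC/C=C(\C)CC(S(=O)(=O)c2ccccc2)/C=C(/C)CC1
F16 | step 18 | [(1R,3Z,7E,11Z)-8,12-dimethyl-1-(6-methylhepta-1,5-dien-2-yl)cyclotetradeca-3,7,11-trien-4-yl]methanol | C=C(CCC=C(C)C)[C@H]1C/C=C(\CO)CC/C=C(\C)CC/C=C(/C)CC1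
F17 | step 18 | (1R,3Z,7E,11Z)-8,12-dimethyl-1-(6-methylhepta-1,5-dien-2-yl)cyclotetradeca-3,7,11-triene-4-carbaldehyde | C=C(CCC=C(C)C)[C@H]1C/C=C(\C=O)CC/C=C(\C)CC/C=C(/C)CC1
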